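**Retrosynthetic overview**
1. Both C–Br bonds are made last: the ring C6–OH is displaced with inversion and the side-chain C2′ silyl ether is converted directly. The side-chain C1′–Cl comes from the C1′ alcohol with inversion.
2. The ring alcohol comes from 1,2-reduction of a 2-substituted 5-chloro-6,6-dimethylcyclohex-2-enone. This six-membered ring is the only ring and is closed by ring-closing metathesis (C1=C2).
3. The acyclic dienone comes from a late C1–C6 union of fragment A (a 2-lithioallylic alkoxide, C4, carrying C1′/C2′) with fragment B (a Weinreb amide, C8, carrying the gem-dimethyl carbon and C4–Cl).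
4. Fragment A: CBS reduction of an α-bromo enone built from methyl glycolate. Fragment B: Brown allylation of a hydroxypivalate-derived aldehyde, then invertive chlorination.

Assumption: atom labels C1–C6, C1′ (CHCl) and C2′ (CH2Br) follow the target named as 6-bromo-1-(2-bromo-1-chloroethyl)-4-chloro-5,5-dimethylcyclohex-1-ene.

**Fragment A**

Step 1
Reactants: 1 methyl glycolate
Product: 2 methyl 2-[(tert-butyldimethylsilyl)oxy]acetate
Conditions: TBSCl, imidazole, CH2Cl2, 0 °C → rt
Reagents that add atoms: tert-butyldimethylsilyl chloride, CC(C)(C)[Si](C)(C)Cl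
Why: Imidazole-promoted silylation caps the primary hydroxyl so that it survives the Grignard, borane and organolithium steps and can later be turned directly into the C2′ bromide.

Step 2
Reactants: 2 methyl 2-[(tert-butyldimethylsilyl)oxy]acetate
Product: 3 2-[(tert-butyldimethylsilyl)oxy]-N-methoxy-N-methylacetamide
Conditions: MeNHOMe·HCl, i-PrMgCl, THF, −20 → 0 °C
Reagents that add atoms: N,O-dimethylhydroxylamine hydrochloride, CNOC.Cl
Why: Direct aminolysis of the ester by the chloromagnesium amide gives a Weinreb amide, an acyl donor that stops at the ketone on Grignard addition.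

Step 3
Reactants: 3 2-[(tert-butyldimethylsilyl)oxy]-N-methoxy-N-methylacetamide
Product: 4 1-[(tert-butyldimethylsilyl)oxy]but-3-en-2-one
Conditions: CH2=CHMgBr, THF, 0 °C; inverse quench into cold 1 M HCl
Reagents that add atoms: vinylmagnesium bromide, C=C[Mg]Br
Why: Weinreb ketone synthesis, in which the chelated tetrahedral adduct collapses only on acidic quench, so no over-addition occurs and the released amine is protonated before it can add to the enone.

Step 4
Reactants: 4 1-[(tert-butyldimethylsilyl)oxy]but-3-en-2-one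
Product: 6 3-bromo-1-[(tert-butyldimethylsilyl)oxy]but-3-en-2-one, via dibromo ketone 5 (not isolated)
Conditions: Br2, CH2Cl2, −78 °C; then Et3N, −78 → 0 °C
Reagents that add atoms: bromine, BrBr
Why: Bromine addition to the enone followed by E1cB loss of HBr (the α-proton is the acidic one, the β-bromide leaves) gives the α-bromo enone, which is a good CBS substrate and the latent vinyllithium.

Step 5
Reactants: 6 3-bromo-1-[(tert-butyldimethylsilyl)oxy]but-3-en-2-one
Product: 7 (2S)-3-bromo-1-[(tert-butyldimethylsilyl)oxy]but-3-en-2-ol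
Conditions: (R)-2-methyl-CBS-oxazaborolidine (20 mol%), BH3·SMe2, THF, −20 °C; MeOH quench
Reagents that add atoms: none
Why: Corey–Bakshi–Shibata reduction in which the 1-bromovinyl group is the large substituent, so the (R)-catalyst gives the (S)-carbinol that becomes C1′ (later inverted to the chloride).

**Fragment B**

Step 6
Reactants: 8 3-hydroxy-2,2-dimethylpropanoic acid
Product: 9 methyl 3-hydroxy-2,2-dimethylpropanoate
Conditions: MeOH, H2SO4 (cat.), reflux
Reagents that add atoms: methanol, CO
Why: Fischer esterification protects the acid as the ester that later becomes the Weinreb amide.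

Step 7
Reactants: 9 methyl 3-hydroxy-2,2-dimethylpropanoate
Product: 10 methyl 2,2-dimethyl-3-oxopropanoate
Conditions: PhI(OAc)2 (1.1 equiv), TEMPO (10 mol%), CH2Cl2, rt
Reagents that add atoms: none
Why: TEMPO (oxoammonium) oxidation of the primary neopentyl alcohol stops cleanly at the non-enolisable aldehyde.

Step 8
Reactants: 10 methyl 2,2-dimethyl-3-oxopropanoate
Product: 12 methyl (3S)-3-hydroxy-2,2-dimethylhex-5-enoate, via borinate ester 11 (not isolated)
Conditions: (−)-Ipc2BOMe [from (+)-α-pinene], CH2=CHCH2MgBr, Et2O, 0 °C → rt; then 10, −78 °C; then 3 M NaOH, 30% H2O2, 0 °C → rt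
Reagents that add atoms: allylmagnesium bromide, C=CC[Mg]Br (allyl group, delivered through the allylborane made in the flask)
Why: Brown allylboration through a chair Zimmerman–Traxler transition state, where the (+)-α-pinene-derived reagent attacks the Si face of α-quaternary aldehydes and sets the (S)-carbinol that becomes C4 after inversion.

Step 9
Reactants: 12 methyl (3S)-3-hydroxy-2,2-dimethylhex-5-enoate
Product: 14 methyl (3R)-3-chloro-2,2-dimethylhex-5-enoate, via triflate 13 (not isolated)
Conditions: Tf2O, 2,6-lutidine, CH2Cl2, −78 °C; then n-Bu4NCl, −78 → 0 °C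
Reagents that add atoms: tetrabutylammonium chloride, CCCC[N+](CCCC)(CCCC)CCCC.[Cl-]
Why: Triflate activation followed by SN2 displacement with chloride inverts the carbinol to the (R)-chloride (C4 of the target), with ionisation disfavoured by the β-ester and no hydrogen on the quaternary neighbour to eliminate.

Step 10
Reactants: 14 methyl (3R)-3-chloro-2,2-dimethylhex-5-enoate
Product: 15 (3R)-3-chloro-N-methoxy-N,2,2-trimethylhex-5-enamide
Conditions: MeNHOMe·HCl, i-PrMgCl, THF, −20 → 0 °C
Reagents that add atoms: N,O-dimethylhydroxylamine hydrochloride, CNOC.Cl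
Why: Ester aminolysis to the Weinreb amide as in step 2, and the chloride is safe because the α-carbon is quaternary and cannot start an E1cB elimination.

**Coupling and endgame**

Step 11
Reactants: 7 (2S)-3-bromo-1-[(tert-butyldimethylsilyl)oxy]but-3-en-2-ol; 15 (3R)-3-chloro-N-methoxy-N,2,2-trimethylhex-5-enamide
Product: 17 (2R,6R)-1-[(tert-butyldimethylsilyl)oxy]-6-chloro-2-hydroxy-5,5-dimethyl-3-methylidenenon-8-en-4-one, via dilithio alkoxide 16 (not isolated)
Conditions: 7, n-BuLi (1.0 equiv), Et2O, −78 °C; t-BuLi (2.0 equiv), −78 °C; then 15, −78 → −20 °C; aq. NH4Cl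
Reagents that add atoms: none
Why: Bromine–lithium exchange on the lithium alkoxide of 7 gives a vinyllithium whose only β-leaving group is an oxide (no allene formation), and its Weinreb ketone synthesis with 15 joins the two fragments at C1–C6 without creating a new stereocenter.

Step 12
Reactants: 17 (2R,6R)-1-[(tert-butyldimethylsilyl)oxy]-6-chloro-2-hydroxy-5,5-dimethyl-3-methylidenenon-8-en-4-one
Product: 18 (5R)-2-[(1R)-2-[(tert-butyldimethylsilyl)oxy]-1-hydroxyethyl]-5-chloro-6,6-dimethylcyclohex-2-en-1-one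
Conditions: second-generation Grubbs catalyst RuCl2(=CHPh)(PCy3)(H2IMes) (5 mol%), CH2Cl2 (5 mM), 40 °C
Reagents that add atoms: none
Why: Ring-closing metathesis between the terminal vinyl group and the 1,1-disubstituted enone alkene closes the six-membered ring with loss of ethene, helped by the gem-dimethyl effect.

Step 13
Reactants: 18 (5R)-2-[(1R)-2-[(tert-butyldimethylsilyl)oxy]-1-hydroxyethyl]-5-chloro-6,6-dimethylcyclohex-2-en-1-one
Product: 19 (1S,5R)-2-[(1R)-2-[(tert-butyldimethylsilyl)oxy]-1-hydroxyethyl]-5-chloro-6,6-dimethylcyclohex-2-en-1-ol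
Conditions: NaBH4, CeCl3·7H2O, MeOH, −78 °C
Reagents that add atoms: none
Why: Luche 1,2-reduction, where hydride adds axially, anti to the pseudo-axial methyl of the half-chair that keeps C–Cl equatorial, giving the ring alcohol cis to the C4 chlorine.

Step 14
Reactants: 19 (1S,5R)-2-[(1R)-2-[(tert-butyldimethylsilyl)oxy]-1-hydroxyethyl]-5-chloro-6,6-dimethylcyclohex-2-en-1-ol
Product: 20 (1R,5R)-2-[(1S)-2-[(tert-butyldimethylsilyl)oxy]-1-chloroethyl]-5-chloro-6,6-dimethylcyclohex-2-en-1-ol
Conditions: PPh3 (1.1 equiv), Cl3CC(O)CCl3, CH2Cl2, −20 → 0 °C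
Reagents that add atoms: hexachloroacetone, ClC(Cl)(Cl)C(=O)C(Cl)(Cl)Cl
Why: Appel-type chlorination, in which the oxyphosphonium of the unhindered side-chain allylic alcohol collapses by SN2 with inversion to the (S)-chloride while the neopentyl-type ring alcohol reacts far more slowly.

Step 15
Reactants: 20 (1R,5R)-2-[(1S)-2-[(tert-butyldimethylsilyl)oxy]-1-chloroethyl]-5-chloro-6,6-dimethylcyclohex-2-en-1-ol
Product: 21 (4R,6S)-6-bromo-1-[(1S)-2-bromo-1-chloroethyl]-4-chloro-5,5-dimethylcyclohex-1-ene
Conditions: Ph3PBr2 (2.5 equiv), 2,6-lutidine, CH2Cl2, −20 °C → rt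
Reagents that add atoms: dibromotriphenylphosphorane, BrP(Br)(c1ccccc1)(c1ccccc1)c1ccccc1
Why: Deoxybromination through oxyphosphonium bromides, where SN2 inversion of the cis ring alcohol places bromine trans to the C4 chlorine (6S) and the primary silyl ether is converted directly into the primary bromide.

**Compound list**
1 | methyl glycolate (methyl 2-hydroxyacetate) | COC(=O)CO | starting material
2 | methyl 2-[(tert-butyldimethylsilyl)oxy]acetate | COC(=O)CO[Si](C)(C)C(C)(C)C | intermediate
3 | 2-[(tert-butyldimethylsilyl)oxy]-N-methoxy-N-methylacetamide | CON(C)C(=O)CO[Si](C)(C)C(C)(C)C | intermediate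
4 | 1-[(tert-butyldimethylsilyl)oxy]but-3-en-2-one | C=CC(=O)CO[Si](C)(C)C(C)(C)C | intermediate
5 | 3,4-dibromo-1-[(tert-butyldimethylsilyl)oxy]butan-2-one (racemic, not isolated) | BrCC(Br)C(=O)CO[Si](C)(C)C(C)(C)C | intermediate
6 | 3-bromo-1-[(tert-butyldimethylsilyl)oxy]but-3-en-2-one | C=C(Br)C(=O)CO[Si](C)(C)C(C)(C)C | intermediate
7 | (2S)-3-bromo-1-[(tert-butyldimethylsilyl)oxy]but-3-en-2-ol (fragment A) | C=C(Br)[C@@H](O)CO[Si](C)(C)C(C)(C)C | intermediate
8 | 3-hydroxy-2,2-dimethylpropanoic acid (hydroxypivalic acid) | OCC(C)(C)C(=O)O | starting material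
9 | methyl 3-hydroxy-2,2-dimethylpropanoate | COC(=O)C(C)(C)CO | intermediate
10 | methyl 2,2-dimethyl-3-oxopropanoate | COC(=O)C(C)(C)C=O | intermediate
11 | methyl (3S)-3-{[bis(isopinocampheyl)boranyl]oxy}-2,2-dimethylhex-5-enoate, Ipc groups from (+)-α-pinene (not isolated) | C=CC[C@H](OB([C@@H]1C[C@@H]2C[C@H]([C@H]1C)C2(C)C)[C@@H]1C[C@@H]2C[C@H]([C@H]1C)C2(C)C)C(C)(C)C(=O)OC | intermediate
12 | methyl (3S)-3-hydroxy-2,2-dimethylhex-5-enoate | C=CC[C@H](O)C(C)(C)C(=O)OC | intermediate
13 | methyl (3S)-2,2-dimethyl-3-[(trifluoromethanesulfonyl)oxy]hex-5-enoate (not isolated) | C=CC[C@H](OS(=O)(=O)C(F)(F)F)C(C)(C)C(=O)OC | intermediate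
14 | methyl (3R)-3-chloro-2,2-dimethylhex-5-enoate | C=CC[C@@H](Cl)C(C)(C)C(=O)OC | intermediate
15 | (3R)-3-chloro-N-methoxy-N,2,2-trimethylhex-5-enamide (fragment B) | C=CC[C@@H](Cl)C(C)(C)C(=O)N(C)OC | intermediate
16 | lithium (2R)-1-[(tert-butyldimethylsilyl)oxy]-3-lithiobut-3-en-2-olate, same spatial arrangement as 7 (not isolated) | C=C([Li])[C@@H](O[Li])CO[Si](C)(C)C(C)(C)C | intermediate
17 | (2R,6R)-1-[(tert-butyldimethylsilyl)oxy]-6-chloro-2-hydroxy-5,5-dimethyl-3-methylidenenon-8-en-4-one | C=CC[C@@H](Cl)C(C)(C)C(=O)C(=C)[C@@H](O)CO[Si](C)(C)C(C)(C)C | intermediate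
18 | (5R)-2-[(1R)-2-[(tert-butyldimethylsilyl)oxy]-1-hydroxyethyl]-5-chloro-6,6-dimethylcyclohex-2-en-1-one | CC1(C)[C@H](Cl)CC=C([C@@H](O)CO[Si](C)(C)C(C)(C)C)C1=O | intermediate
19 | (1S,5R)-2-[(1R)-2-[(tert-butyldimethylsilyl)oxy]-1-hydroxyethyl]-5-chloro-6,6-dimethylcyclohex-2-en-1-ol (ring OH cis to Cl) | CC1(C)[C@H](Cl)CC=C([C@@H](O)CO[Si](C)(C)C(C)(C)C)[C@@H]1O | intermediate
20 | (1R,5R)-2-[(1S)-2-[(tert-butyldimethylsilyl)oxy]-1-chloroethyl]-5-chloro-6,6-dimethylcyclohex-2-en-1-ol (ring OH cis to Cl) | CC1(C)[C@H](Cl)CC=C([C@H](Cl)CO[Si](C)(C)C(C)(C)C)[C@@H]1O | intermediate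
21 | (4R,6S)-6-bromo-1-[(1S)-2-bromo-1-chloroethyl]-4-chloro-5,5-dimethylcyclohex-1-ene | CC1(C)[C@H](Cl)CC=C([C@H](Cl)CBr)[C@H]1Br | target

**Totals**
Total step count: 15.
Longest linear sequence: 10 steps (steps 1–5 then 11–15; steps 6–10 then 11–15 is equally long).

**Three steps most likely to fail**

Step 15 (bromination at the neopentyl-type allylic ring carbinol). Bromide may attack C2 in an SN2′ sense or elimination may win, and the silyl ether has to react in the same pot. The fallback sets out from 19 and comes back at 21. It replaces displacement at C6 by electrophilic bromodesilylation of an allylsilane, which is regiospecific for C6.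
- Silylate the less hindered side-chain hydroxyl of 19 (TESCl, imidazole, −20 °C) to give the C1′ triethylsilyl ether of 19 F5.
- Convert the ring hydroxyl into the ring N-phenylcarbamate F6 (PhNCO, DMAP).
- N-lithiate (n-BuLi) and treat with (PhMe2Si)2CuLi. Silicon is delivered syn and SN2′ to C2, giving the allylsilane F7, with SiMe2Ph on C2 cis to the C4 chlorine and the double bond now C1=C6.
- Remove the triethylsilyl group (PPTS, MeOH) to give the allylsilane alcohol F8.
- Chlorinate C1′ with inversion (PPh3, Cl3CC(O)CCl3) to give the allylsilane chloride F9.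
- Add Br2 (1.0 equiv, CH2Cl2, −78 °C). Anti SE2′ attack puts bromine on C6 opposite to silicon, hence trans to the C4 chlorine, and returns the double bond to C1=C2, giving the ring bromide silyl ether F10.
- Ph3PBr2 then converts the primary silyl ether of F10 into the bromide, which is 21.

Step 9 (SN2 by chloride next to a quaternary carbon). The triflate may eliminate toward the allylic CH2 or rearrange. The fallback sets out from 12 and comes back at 15. It uses ring strain instead of a sulfonate as the activating device.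
- Saponify 12 (LiOH, THF/H2O) to (3S)-3-hydroxy-2,2-dimethylhex-5-enoic acid F1.
- Close F1 by carboxyl activation (PhSO2Cl, pyridine, 0 °C), which leaves the C3–O bond untouched, to give the β-lactone (4S)-3,3-dimethyl-4-(prop-2-en-1-yl)oxetan-2-one F2.
- Open F2 at C4 with chloride (LiCl, DMF, 60 °C). This is alkyl–oxygen cleavage by SN2 with inversion, the mode by which α,α-dimethyl β-lactones are attacked at their β-carbon, and it gives (3R)-3-chloro-2,2-dimethylhex-5-enoic acid F3.
- Convert F3 (carbonyldiimidazole, then MeNHOMe·HCl) into 15.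

Step 14 (chlorination of one of two secondary allylic alcohols). The ring hydroxyl may compete or SN2′ chloride may form. The fallback sets out from 18 and comes back at 20. It changes the order so that the ring hydroxyl does not yet exist when C1′ is chlorinated.
- Treat enone 18 with PPh3 and Cl3CC(O)CCl3 (CH2Cl2, −20 °C) to give (5R)-2-[(1S)-2-[(tert-butyldimethylsilyl)oxy]-1-chloroethyl]-5-chloro-6,6-dimethylcyclohex-2-en-1-one F4.
- Reduce F4 under the Luche conditions of step 13 (NaBH4, CeCl3·7H2O, MeOH, −78 °C), with the same facial preference, to give 20.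

**Further compounds**
F1 | step 9 | (3S)-3-hydroxy-2,2-dimethylhex-5-enoic acid | C=CC[C@H](O)C(C)(C)C(=O)O
F2 | step 9 | (4S)-3,3-dimethyl-4-(prop-2-en-1-yl)oxetan-2-one | C=CC[C@@H]1OC(=O)C1(C)C
F3 | step 9 | (3R)-3-chloro-2,2-dimethylhex-5-enoic acid | C=CC[C@@H](Cl)C(C)(C)C(=O)O
F4 | step 14 | (5R)-2-[(1S)-2-[(tert-butyldimethylsilyl)oxy]-1-chloroethyl]-5-chloro-6,6-dimethylcyclohex-2-en-1-one | CC1(C)[C@H](Cl)CC=C([C@H](Cl)CO[Si](C)(C)C(C)(C)C)C1=O
F5 | step 15 | C1′ triethylsilyl ether of 19 | CC1(C)[C@H](Cl)CC=C([C@@H](O[Si](CC)(CC)CC)CO[Si](C)(C)C(C)(C)C)[C@@H]1O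
F6 | step 15 | ring N-phenylcarbamate of F5 | CC1(C)[C@H](Cl)CC=C([C@@H](O[Si](CC)(CC)CC)CO[Si](C)(C)C(C)(C)C)[C@@H]1OC(=O)Nc1ccccc1
F7 | step 15 | allylsilane: C2-dimethyl(phenyl)silyl cis to the C4 chlorine, double bond C1=C6, side chain C1′-OTES and C2′-OTBS | CC1(C)[C@H](Cl)C[C@H]([Si](C)(C)c2ccccc2)C(=C1)[C@@H](O[Si](CC)(CC)CC)CO[Si](C)(C)C(C)(C)C
F8 | step 15 | allylsilane alcohol (F7 without the triethylsilyl group) | CC1(C)[C@H](Cl)C[C@H]([Si](C)(C)c2ccccc2)C(=C1)[C@@H](O)CO[Si](C)(C)C(C)(C)C
F9 | step 15 | allylsilane chloride (C1′ inverted to the S chloride) | CC1(C)[C@H](Cl)C[C@H]([Si](C)(C)c2ccccc2)C(=C1)[C@H](Cl)CO[Si](C)(C)C(C)(C)C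
F10 | step 15 | tert-butyl{(2S)-2-[(4R,6S)-6-bromo-4-chloro-5,5-dimethylcyclohex-1-en-1-yl]-2-chloroethoxy}dimethylsilane | CC1(C)[C@H](Cl)CC=C([C@H](Cl)CO[Si](C)(C)C(C)(C)C)[C@H]1Br
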